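**Plan**

- Retrosynthesis: the O8–acyl bond is cut last, and O8 is traced back to a methyl ether, giving the symmetric 5,7-dihydroxy-3,6,8,4'-tetramethoxyflavone. In that flavone O1–C2 (ring C) and C4a–C8a (ring A) are cut together, which unfolds it to a 2-pyranone-masked polyketide. The C4a–C4 bond is then cut into a 6-methyl-2-pyranone and a β-methoxyacrylate.
- Forward: two methoxyacetate units and one acetyl unit give 4-hydroxy-3,5-dimethoxy-6-methyl-2-pyranone. Methoxyacetate and 4-methoxybenzoyl chloride give the enol-ether ester. The two are joined at C4a–C4, and one flask then closes ring A (Claisen) and ring C (addition–elimination).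
- Enabling feature: ring A (C4a, C5, C6, C7, C8, C8a) is an acylphloroglucinol oxygenated on every carbon. Carbonyl-derived C5, C7 and C8a alternate with methoxy-bearing C6 and C8, so the ring is a folded chain of methoxyacetate units. With O8 as a methyl ether the ring is symmetric about the C4a–C7 axis, so either ortho hydroxyl closes ring C to the same flavone.
- O8 is afterwards singled out through its para relation to O5 (5,8-quinone, then reduction). It is acylated while O5 is chelated and O7 is benzylated.
- Stereochemistry: the target has no stereocentre, and the enol-ether geometry of the precursor is erased in ring C closure, so nothing has to be controlled.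

Key step: step 7

Remark: the enol-ether double bond is drawn E (the two methoxy groups trans); the Z isomer would converge on the same flavone. β-Dicarbonyl compounds are drawn as keto forms, and their CH(OMe) centres are racemic and labile.

**Route**

Step 1
Reactants: 1 methyl methoxyacetate (two molecules)
Product: 2 methyl 2,4-dimethoxy-3-oxobutanoate (racemic)
Conditions: NaH (0.55 equiv per ester), THF, 0 °C to reflux; then 1 M HCl, 0 °C
Reagents that add atoms: none
Why: Claisen self-condensation, in which the α-methoxy ester is both a ready enolate precursor and an activated acyl acceptor, and deprotonation of the β-keto ester product by the base drives the equilibrium.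

Step 2
Reactants: 2 methyl 2,4-dimethoxy-3-oxobutanoate; 3 N-methoxy-N-methylacetamide
Product: 4 methyl 2,4-dimethoxy-3,5-dioxohexanoate
Conditions: LiN(i-Pr)2 (2.2 equiv), THF, −78 to 0 °C; then 3 (1.1 equiv), −78 to 0 °C; then 1 M HCl
Reagents that add atoms: none
Why: γ-Acylation of a β-keto ester dianion, in which the second deprotonation occurs at the methoxymethyl carbon, only this more basic terminus attacks the N-methoxy-N-methylamide, and the chelated tetrahedral adduct persists until the quench so the diketo ester never meets the carbanion.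

Step 3
Reactants: 4 methyl 2,4-dimethoxy-3,5-dioxohexanoate
Product: 5 4-hydroxy-3,5-dimethoxy-6-methyl-2H-pyran-2-one
Conditions: DBU (1.1 equiv), toluene, reflux; then 1 M HCl
Reagents that add atoms: none
Why: Base-mediated lactonization of a 3,5-diketo ester, in which the C5 enol oxygen attacks the methyl ester (6-exo-trig) to give the conjugated 4-hydroxy-2-pyranone as the thermodynamic sink, while DBU is too weak to generate the methyl carbanion needed for a competing carbocyclization.

Step 4
Reactants: 1 methyl methoxyacetate; 6 4-methoxybenzoyl chloride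
Product: 7 methyl 2-methoxy-3-(4-methoxyphenyl)-3-oxopropanoate (racemic)
Conditions: LiN(i-Pr)2 (2.1 equiv), 1 (2.1 equiv), THF, −78 °C; then 6 (1.0 equiv), −78 °C; then 1 M HCl
Reagents that add atoms: none
Why: Crossed Claisen-type C-acylation of a preformed lithium ester enolate, chosen with the acid chloride because it reacts at −78 °C faster than self-condensation of the activated methoxyacetate, with the second enolate equivalent removing the acidic proton of the product.

Step 5
Reactants: 7 methyl 2-methoxy-3-(4-methoxyphenyl)-3-oxopropanoate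
Product: 8 methyl (2E)-2,3-dimethoxy-3-(4-methoxyphenyl)prop-2-enoate
Conditions: Me2SO4 (1.2 equiv), Cs2CO3 (1.5 equiv), DMF, 0 °C to rt
Reagents that add atoms: dimethyl sulfate, COS(=O)(=O)OC
Why: O-Alkylation of a β-keto ester enolate, favoured by a caesium counter-ion, a dipolar aprotic solvent and a hard methylating agent, and further helped because C-methylation would create a quaternary methoxy-bearing carbon.

Step 6
Reactants: 5 4-hydroxy-3,5-dimethoxy-6-methyl-2H-pyran-2-one; 8 methyl (2E)-2,3-dimethoxy-3-(4-methoxyphenyl)prop-2-enoate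
Product: 9 4-hydroxy-3,5-dimethoxy-6-[(3E)-3,4-dimethoxy-4-(4-methoxyphenyl)-2-oxobut-3-en-1-yl]-2H-pyran-2-one
Conditions: 5, LiN(i-Pr)2 (3.2 equiv), THF–DMPU, −78 °C; then 8 (1.0 equiv), −78 to 0 °C; then 0.5 M HCl, 0 °C
Reagents that add atoms: none
Why: Claisen-type acylation of the dianion of a 4-hydroxy-6-methyl-2-pyranone, in which the 6-methyl carbanion adds to the ester carbonyl of 8 (no α-hydrogen, fully substituted β-carbon that discourages conjugate attack) and the third equivalent of base stores the product as its enolate.

Step 7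
Reactants: 9 4-hydroxy-3,5-dimethoxy-6-[(3E)-3,4-dimethoxy-4-(4-methoxyphenyl)-2-oxobut-3-en-1-yl]-2H-pyran-2-one
Product: 12 5,7-dihydroxy-3,6,8-trimethoxy-2-(4-methoxyphenyl)-4H-chromen-4-one, via open-chain triketo ester 10 (not isolated), via acylphloroglucinol enone 11 (not isolated)
Conditions: Mg(OMe)2 (6 equiv), MeOH, reflux, N2; then 2 M HCl, 50 °C
Reagents that add atoms: none
Why: Proposed new method: magnesium-bound methoxide opens the lactone of 9 at its carbonyl carbon (future C8a) to the chelated triketo ester 10, whose C4a methylene, the only unsubstituted and most acidic carbon, attacks the ester carbon in a 6-exo-trig Claisen condensation, and loss of methoxide followed by enolization gives the aromatic ring A of 11. A hydroxyl ortho to the new aryl ketone then adds to C2 of the β-methoxy enone in a 6-endo-trig oxa-Michael addition and methanol is eliminated (completed in the acid finish), which forms O1–C2 and ring C. The closest known reactions are the Mg(OMe)2-mediated Claisen cyclization of 6-(2-oxoalkyl)-4-hydroxy-2-pyranones to acylphloroglucinols and the addition–elimination closure of 2-hydroxyaryl β-alkoxyvinyl or β-aminovinyl ketones to chromones; their combination in one flask on a chain methoxylated at every second carbon is what is new. No stereocentre is formed, and the enol-ether geometry is lost in the addition–elimination. The step needs C-acylation at C8a ahead of aldol closure of C8 onto C4 and ahead of O-cyclization of the C5 enolate oxygen onto C2; magnesium chelation of the 1,3-dicarbonyl units, the vinylogous-ester character of the C4 carbonyl and the fully substituted C2 should secure this, with irreversible aromatization draining reversible side equilibria. Because C6 and C8 both carry methoxy, the two ortho hydroxyls are equivalent and ring C closure poses no regiochemical question.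

Step 8
Reactants: 12 5,7-dihydroxy-3,6,8-trimethoxy-2-(4-methoxyphenyl)-4H-chromen-4-one
Product: 13 7-(benzyloxy)-5-hydroxy-3,6,8-trimethoxy-2-(4-methoxyphenyl)-4H-chromen-4-one
Conditions: BnBr (1.05 equiv), K2CO3 (1.5 equiv), acetone, reflux
Reagents that add atoms: benzyl bromide, BrCc1ccccc1
Why: Williamson etherification, selective because the 7-hydroxyl is the acidic, non-chelated phenol whereas the 5-hydroxyl is held in a hydrogen bond to the C4 carbonyl.

Step 9
Reactants: 13 7-(benzyloxy)-5-hydroxy-3,6,8-trimethoxy-2-(4-methoxyphenyl)-4H-chromen-4-one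
Product: 14 7-(benzyloxy)-3,6-dimethoxy-2-(4-methoxyphenyl)-4H-chromene-4,5,8-trione
Conditions: (NH4)2Ce(NO3)6 (2.2 equiv), MeCN–H2O, 0 °C
Reagents that add atoms: water, O
Why: Oxidative demethylation of a 4-methoxyphenol to a para-quinone by tetravalent cerium, in which the C5 phenol is oxidized, water adds ipso at the para carbon C8 and methanol is lost, while ethers without a free phenol are left alone.

Step 10
Reactants: 14 7-(benzyloxy)-3,6-dimethoxy-2-(4-methoxyphenyl)-4H-chromene-4,5,8-trione
Product: 15 7-(benzyloxy)-5,8-dihydroxy-3,6-dimethoxy-2-(4-methoxyphenyl)-4H-chromen-4-one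
Conditions: Na2S2O4 (excess), EtOAc–H2O, rt, Ar
Reagents that add atoms: none
Why: Quinone-to-hydroquinone reduction with Na2S2O4 under two-phase conditions is fast and chemoselective, leaving the benzyl ether, the chromone double bond and the methyl ethers untouched.

Step 11
Reactants: 15 7-(benzyloxy)-5,8-dihydroxy-3,6-dimethoxy-2-(4-methoxyphenyl)-4H-chromen-4-one; 16 3-methylbutanoyl chloride (isovaleryl chloride)
Product: 17 7-(benzyloxy)-5-hydroxy-3,6-dimethoxy-2-(4-methoxyphenyl)-4-oxo-4H-chromen-8-yl 3-methylbutanoate
Conditions: 16 (1.1 equiv), pyridine, CH2Cl2, −20 to 0 °C, Ar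
Reagents that add atoms: none
Why: Chemoselective pyridine-mediated esterification with an acid chloride, since the 8-hydroxyl is a free phenol while the 5-hydroxyl is deactivated by its hydrogen bond to the C4 carbonyl, so one equivalent at low temperature should acylate O8 only.

Step 12
Reactants: 17 7-(benzyloxy)-5-hydroxy-3,6-dimethoxy-2-(4-methoxyphenyl)-4-oxo-4H-chromen-8-yl 3-methylbutanoate
Product: 18 5,7-dihydroxy-3,6-dimethoxy-2-(4-methoxyphenyl)-4-oxo-4H-chromen-8-yl 3-methylbutanoate
Conditions: H2 (1 atm), 10% Pd/C, EtOAc, rt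
Reagents that add atoms: none
Why: Catalytic hydrogenolysis of a benzyl aryl ether in a neutral aprotic solvent frees the 7-hydroxyl without touching the aryl ester, the methyl ethers or the chromone, and the absence of base and alcohol avoids acyl migration and transesterification.

**Compound list**

1 | methyl methoxyacetate | COCC(=O)OC | starting material
2 | methyl 2,4-dimethoxy-3-oxobutanoate (racemic) | COCC(=O)C(OC)C(=O)OC | intermediate
3 | N-methoxy-N-methylacetamide | CON(C)C(C)=O | starting material
4 | methyl 2,4-dimethoxy-3,5-dioxohexanoate (mixture of diastereomers and tautomers) | CC(=O)C(OC)C(=O)C(OC)C(=O)OC | intermediate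
5 | 4-hydroxy-3,5-dimethoxy-6-methyl-2H-pyran-2-one | CC1=C(OC)C(O)=C(OC)C(=O)O1 | intermediate
6 | 4-methoxybenzoyl chloride | COc1ccc(cc1)C(Cl)=O | starting material
7 | methyl 2-methoxy-3-(4-methoxyphenyl)-3-oxopropanoate (racemic) | COC(C(=O)OC)C(=O)c1ccc(OC)cc1 | intermediate
8 | methyl (2E)-2,3-dimethoxy-3-(4-methoxyphenyl)prop-2-enoate | COC(=O)/C(OC)=C(\OC)c1ccc(OC)cc1 | intermediate
9 | 4-hydroxy-3,5-dimethoxy-6-[(3E)-3,4-dimethoxy-4-(4-methoxyphenyl)-2-oxobut-3-en-1-yl]-2H-pyran-2-one | O=C1OC(CC(=O)/C(OC)=C(\OC)c2ccc(OC)cc2)=C(OC)C(O)=C1OC | intermediate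
10 | methyl (8E)-2,4,8,9-tetramethoxy-9-(4-methoxyphenyl)-3,5,7-trioxonon-8-enoate (magnesium chelate in the flask; not isolated) | COC(=O)C(OC)C(=O)C(OC)C(=O)CC(=O)/C(OC)=C(\OC)c1ccc(OC)cc1 | intermediate
11 | (2E)-2,3-dimethoxy-3-(4-methoxyphenyl)-1-(2,4,6-trihydroxy-3,5-dimethoxyphenyl)prop-2-en-1-one (not isolated) | O=C(c1c(O)c(OC)c(O)c(OC)c1O)/C(OC)=C(\OC)c1ccc(OC)cc1 | intermediate
12 | 5,7-dihydroxy-3,6,8-trimethoxy-2-(4-methoxyphenyl)-4H-chromen-4-one (5,7-dihydroxy-3,6,8,4'-tetramethoxyflavone) | COc1ccc(-c2oc3c(OC)c(O)c(OC)c(O)c3c(=O)c2OC)cc1 | intermediate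
13 | 7-(benzyloxy)-5-hydroxy-3,6,8-trimethoxy-2-(4-methoxyphenyl)-4H-chromen-4-one | COc1ccc(-c2oc3c(OC)c(OCc4ccccc4)c(OC)c(O)c3c(=O)c2OC)cc1 | intermediate
14 | 7-(benzyloxy)-3,6-dimethoxy-2-(4-methoxyphenyl)-4H-chromene-4,5,8-trione | COc1ccc(cc1)C1=C(OC)C(=O)C2=C(O1)C(=O)C(OCc1ccccc1)=C(OC)C2=O | intermediate
15 | 7-(benzyloxy)-5,8-dihydroxy-3,6-dimethoxy-2-(4-methoxyphenyl)-4H-chromen-4-one | COc1ccc(-c2oc3c(O)c(OCc4ccccc4)c(OC)c(O)c3c(=O)c2OC)cc1 | intermediate
16 | 3-methylbutanoyl chloride (isovaleryl chloride) | CC(C)CC(=O)Cl | starting material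
17 | 7-(benzyloxy)-5-hydroxy-3,6-dimethoxy-2-(4-methoxyphenyl)-4-oxo-4H-chromen-8-yl 3-methylbutanoate | COc1ccc(-c2oc3c(OC(=O)CC(C)C)c(OCc4ccccc4)c(OC)c(O)c3c(=O)c2OC)cc1 | intermediate
18 | 5,7-dihydroxy-3,6-dimethoxy-2-(4-methoxyphenyl)-4-oxo-4H-chromen-8-yl 3-methylbutanoate (5,7,8-trihydroxy-3,6,4'-trimethoxyflavone 8-isovalerate) | COc1ccc(-c2oc3c(OC(=O)CC(C)C)c(O)c(OC)c(O)c3c(=O)c2OC)cc1 | target

**Step count**

Total: 12 steps. Longest linear sequence: 10 steps (steps 1, 2, 3, 6, 7, 8, 9, 10, 11, 12); steps 4 and 5 form the side branch.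

**Steps most likely to fail**

Step 7 (the proposed new method). The opened chain may close through oxygen instead of carbon: the C5 enolate oxygen can add to C2 and expel methoxide to give a 4-pyranone. The aldol closure of C8 onto C4 may compete, methoxide may cleave the methoxylated chain by retro-Claisen reaction, or ring C may fail to close in the same flask. The fallback sets out from 5 and returns at 12, and builds ring C only after ring A exists. The dianion of 5 (LiN(i-Pr)2, THF, −78 °C) would be acylated with methyl methoxyacetate 1 to give 4-hydroxy-3,5-dimethoxy-6-(3-methoxy-2-oxopropyl)-2H-pyran-2-one F1. This pyranone has no enol-ether terminus, so Mg(OMe)2 in methanol should convert it by the established pyranone-to-acylphloroglucinol Claisen cyclization into 2-methoxy-1-(2,4,6-trihydroxy-3,5-dimethoxyphenyl)ethan-1-one F2. An Allan–Robinson condensation of F2 with 4-methoxybenzoic anhydride and sodium 4-methoxybenzoate (about 180 °C, then KOH in aqueous methanol to cleave O-aroyl groups, then acid) would close ring C and deliver 12.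

Step 6. The vinylogous carbanion may fail to add to the hindered, electron-rich acrylate carbonyl, may attack the β-carbon with loss of methoxide, or may be quenched by proton transfer. The fallback sets out from 8 and returns at 9, and replaces acylation by an aldol addition to a far more electrophilic aldehyde followed by oxidation. Reduction of 8 with i-Bu2AlH (CH2Cl2, −78 °C) would give (2E)-2,3-dimethoxy-3-(4-methoxyphenyl)prop-2-en-1-ol F3. Oxidation with MnO2 (CH2Cl2, rt) would give (2E)-2,3-dimethoxy-3-(4-methoxyphenyl)prop-2-enal F4. Addition of the dianion of 5 to F4 at −78 °C, with a buffered quench near pH 5 to spare the acid-labile allylic enol ether, would give racemic 4-hydroxy-6-[(3E)-2-hydroxy-3,4-dimethoxy-4-(4-methoxyphenyl)but-3-en-1-yl]-3,5-dimethoxy-2H-pyran-2-one F5. Oxidation of this allylic alcohol with MnO2 would then give 9.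

Step 9. One-electron oxidation by cerium may go astray: water may attack ipso at the ortho carbon C6 instead of C8, the benzyl ether or the anisyl ring may be oxidized, or the electron-rich ring may be nitrated. The fallback sets out from 13 and returns at 14. It uses a phenol-bound two-electron oxidation with PhI(OAc)2 in methanol at 0 °C, which should deliver methanol to the para carbon and give the quinone monoketal 7-(benzyloxy)-3,6,8,8-tetramethoxy-2-(4-methoxyphenyl)-8H-chromene-4,5-dione F6. Mild hydrolysis of F6 (aqueous oxalic acid, THF, rt) would release quinone 14.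

**Further compounds**

F1 | step 7 | 4-hydroxy-3,5-dimethoxy-6-(3-methoxy-2-oxopropyl)-2H-pyran-2-one | COCC(=O)CC1=C(OC)C(O)=C(OC)C(=O)O1
F2 | step 7 | 2-methoxy-1-(2,4,6-trihydroxy-3,5-dimethoxyphenyl)ethan-1-one | COCC(=O)c1c(O)c(OC)c(O)c(OC)c1O
F3 | step 6 | (2E)-2,3-dimethoxy-3-(4-methoxyphenyl)prop-2-en-1-ol | OC/C(OC)=C(\OC)c1ccc(OC)cc1
F4 | step 6 | (2E)-2,3-dimethoxy-3-(4-methoxyphenyl)prop-2-enal | O=C/C(OC)=C(\OC)c1ccc(OC)cc1
F5 | step 6 | 4-hydroxy-6-[(3E)-2-hydroxy-3,4-dimethoxy-4-(4-methoxyphenyl)but-3-en-1-yl]-3,5-dimethoxy-2H-pyran-2-one (racemic) | O=C1OC(CC(O)/C(OC)=C(\OC)c2ccc(OC)cc2)=C(OC)C(O)=C1OC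
F6 | step 9 | 7-(benzyloxy)-3,6,8,8-tetramethoxy-2-(4-methoxyphenyl)-8H-chromene-4,5-dione | COc1ccc(cc1)C1=C(OC)C(=O)C2=C(O1)C(OC)(OC)C(OCc1ccccc1)=C(OC)C2=O
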